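## Analysis of the target

Compound 28 is a tridepside: three benzene rings joined head to tail by two aryl ester bonds, with no ring fusion. Ring A is a 3,4-dihydroxy-6-methoxy-2-methylbenzoyl group esterified to the C4 oxygen of ring B, a 2-hydroxy-6-methylbenzoyl group, which is in turn esterified to the C4 oxygen of ring C, a 2-hydroxy-6-methylbenzoic acid with a free carboxyl. There is no stereocentre and no stereogenic double bond, so nothing has to be set or preserved stereochemically. The sensitive groups are the two phenyl esters (open to hydrolysis, alcoholysis and acyl migration under base), the free salicylic acid of ring C (which decarboxylates on heating) and the catechol of ring A (which oxidises in basic, aerated media), so the final deprotection has to be neutral and non-nucleophilic. The difficulty is twofold: each inter-ring ester joins a phenol to a benzoyl carbon flanked by two ortho substituents, and five phenolic oxygens and one carboxyl must be told apart, among them a ring A C6 methyl ether that sits ortho to a carbonyl exactly as the free ring C C2 hydroxyl does. The strategy rests on ring C: its atoms C3, C4, C5 and C6, with the oxygen on C4 and the methyl on C6, are the C3 to C6 segment of triacetic acid lactone 4. The C4 hydroxyl of 4 is a vinylogous carboxylic acid and can take on the ring B acyl group before ring C exists, and C1 and C2 of ring C, with carboxyl and oxygen attached, can then be delivered as one two-carbon alkyne while the lactone bridge leaves.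

## Retrosynthetic reasoning

**28 to 27.** The last operation must be neutral. The ring A C3 and C4 hydroxyls and the ring C carboxyl are therefore traced back to benzyl groups in 27, and three O–CH2 bonds are cut by hydrogenolysis. This touches neither the aryl esters nor the ring A methyl ether.

**27 to 25 and 26.** The ester bond between the ring A carbonyl carbon and the ring B C4 oxygen is cut, giving triol 25 and acid chloride 26, made from acid 21. This bond is made last because ring A carries a methyl ether ortho to its carbonyl, and the Lewis acid treatment that must free the ring C C2 oxygen earlier would remove it as well. The forward acylation has to pick ring B C4–OH among three phenols. The other two, at C2 of rings B and C, are hydrogen-bonded to and flanked by ester carbonyls, which is the basis for the selection.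

**25 to 24 to 23.** No skeletal bond is cut. Ester 25 is the carboxyl-benzylated form of acid 24, and 24 comes from 23 by removal of one methyl and three benzyl groups in a single Lewis acid treatment. The methyl group on the ring C C2 oxygen is imposed by the key step, and its chelation-assisted removal cannot spare benzyl groups. It is therefore simplest to strip everything and put one benzyl group back on the carboxyl, which alkylates far more readily than any phenol under bicarbonate conditions.

**23 to 6 and 12.** This is the key disconnection. Ring C is cut at C2–C3 and at C1–C6, and C3 and C6 are re-bridged by a lactone unit, which gives pyrone 6 and alkyne 12. Cutting the ring rather than the ring B to ring C ester means this ester is carried intact through the ring construction and is never formed on a chelated phenol. The forward reaction is a [4+2] cycloaddition followed by loss of the bridge, and it must place the ester-bearing carbon of 12 on C6 of the pyrone. The oxygen substituent of 12 is methyl because a group with a β-hydrogen or a benzylic O–C bond would not survive the temperature of the cycloaddition.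

**6 to 5 and 4, then 5 to 3 to 2 to 1.** The ester C(=O)–O bond of 6 is cut to acid chloride 5 and lactone 4. The nucleophile is the single, acidic, unflanked hydroxyl of 4, so no choice between hydroxyls arises. Acid chloride 5 comes from acid 3, which is reached from orsellinic acid 1 by exhaustive benzylation to 2 and saponification.

**12 to 11 and 10, then 11 to 9 to 8 to 7.** The bond between the alkyne carbon and the carbonyl carbon is cut, giving acetylide 11 and chloroformate 10. Acetylide 11 is made from isolated alkyne 9, which comes from chloroacetal 7 through acetylide 8 by double elimination. Alkyne 9 is isolated because the methoxide and amide set free in its formation would otherwise attack 10 and add to the polarised triple bond of 12.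

**21 to 20 to 18 to 17 to 15 to 13.** Acid 21 is the oxidation product of aldehyde 20. The bond between ring A C1 and the formyl carbon is cut, leading through iminium salt 19 to arene 18, where this position is para to one benzyloxy group, ortho to the methoxy group and next to the methyl group. Arene 18 is the dibenzyl ether of catechol 17. The second catechol oxygen of 17 is traced, through formate 16, to the formyl group of salicylaldehyde 15 (aryl migration to oxygen). Aldehyde 15 comes, through benzylic alcohol 14, from phenol 13 by formylation at its only free ortho position.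

## Alternatives that were turned down

**Alternative 1:** Ring A would be cut at its C1–C2 bond and unfolded into an open-chain tetraketide that carries the future C3 oxygen as a benzyl ether, tert-butyl 6-(benzyloxy)-7,7-dimethoxy-3,5-dioxooctanoate (A2, racemic; the ketal stands for the mask on C7).
- Forward key step: mild acid frees the C7 ketone, base lets the C2 carbanion add to it, and loss of water and enolisation give tert-butyl 3-(benzyloxy)-4,6-dihydroxy-2-methylbenzoate (A1).
- For it: the oxygenation pattern of ring A is written into the chain, so no aromatic substitution has to choose between two open positions. The three oxygens of A1 emerge already differentiated, so benzylation at C4, methylation at C6 and acidolysis of the tert-butyl ester would lead to acid 21.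
- Where it is stronger: regiochemical certainty for ring A. Step 9 of the chosen route depends on directing effects.
- Against it: A2 needs several steps of polyanion chemistry, and the unmasked chain can also close through oxygen onto the ester to give a 4-hydroxy-2-pyrone. Above all, the ring construction is spent on ring A, which ordinary arene chemistry reaches in five steps from 13, while both inter-ring esters still have to be made by acylating phenols.
- What the chosen strategy offers instead: its ring construction is placed where it relieves an esterification. The ring B to ring C ester is formed on the single acidic hydroxyl of 4 before ring C exists.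

**Alternative 2:** Ring B would be assembled on an existing ring C ester by cutting ring B at C2–C3, C4–C5 and C1–C2. This leads to the diazoketone benzyl 2-(benzyloxy)-4-{[(2E)-5-diazo-3-methyl-4-oxopent-2-enoyl]oxy}-6-methylbenzoate (A4) and the ynol ether 1-[(ethynyloxy)methyl]-4-methoxybenzene (A5).
- Forward key step: irradiation triggers Wolff rearrangement of A4 to a vinylketene, [2+2] addition of A5 gives a vinylcyclobutenone, and 4-electron ring opening followed by 6-electron electrocyclisation delivers benzyl 2-(benzyloxy)-4-({2-hydroxy-4-[(4-methoxybenzyl)oxy]-6-methylbenzoyl}oxy)-6-methylbenzoate (A3).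
- For it: like the chosen route it forms the inter-ring ester before the ring, and it does so by acylating a phenol with an unhindered enoyl group, which is easier than acylating 4 with 5. A3 also emerges with orthogonal protection: the 4-methoxybenzyl ether on ring B C4 can be removed oxidatively.
- Where it is stronger: protecting-group economy after the key step. Ring A could be attached without the global dealkylation and re-benzylation of steps 12 and 13 (three operations against four).
- Against it: A4 takes more steps than 6, since a methyl-substituted butenedioic half-ester must be made regioselectively, activated and homologated with a diazoalkane. As an aryl ester it is photolabile, so a photo-Fries shift competes with the Wolff rearrangement. A5 is a benzylic alkynyl ether, a class that rearranges sigmatropically on mild warming, whereas the later stages of this benzannulation need heat.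
- What the chosen strategy offers instead: bench-handled partners made in three and two steps, a purely thermal key step, and a gas as the only by-product.

**Alternative 3:** Ring B would again be built on ring C, but by the biosynthetic logic. The ring B to ring C ester C–O bond and the ring B C1–C6 bond are cut, leading to the diketo-dioxinone 6-(2,4-dioxopentyl)-2,2-dimethyl-4H-1,3-dioxin-4-one (A7) and benzyl 2,4-dihydroxy-6-methylbenzoate (A8).
- Forward key step: heating A7 releases an acylketene, and the C4 hydroxyl of A8 adds to it to give the aryl triketo ester benzyl 2-hydroxy-6-methyl-4-[(3,5,7-trioxooctanoyl)oxy]benzoate (A9). Base then closes ring B by aldol addition of chain C2 to the C7 ketone and aromatisation, giving benzyl 4-[(2,4-dihydroxy-6-methylbenzoyl)oxy]-2-hydroxy-6-methylbenzoate (A6).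
- For it: A6 is the same substance as compound 25 of the chosen route. It would be reached in roughly four steps, with no protecting group on ring B, no hindered acylation (the ester comes from ketene capture) and no dealkylation.
- Where it is stronger: step economy, clearly. The chosen route needs eight steps to 25.
- Against it: A9 is an aryl ester of a β-keto acid, an activated acyl donor with a phenoxide leaving group. Under the base needed for the aldol closure, the C5 enolate oxygen can attack C1 and expel A8, forming a 4-hydroxy-2-pyrone and destroying the ester just made. The alkyl esters on which this cyclisation is normally run have no such leaving group. The acylketene can also re-form from A9.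
- What the chosen strategy offers instead: it gives up brevity for a ring closure that is neutral and has no competing cyclisation mode, and it carries the inter-ring ester as an ordinary aroyl ester that is never part of a β-keto ester.

Key step: step 11

Assumption: 4-methoxy-2-methylphenol 13 is treated as a purchasable phenol, and the low-boiling alkyne 9 is kept and transferred as a cold THF solution.

## Route

Step 1
Reactants: 1 orsellinic acid (2,4-dihydroxy-6-methylbenzoic acid)
Product: 2 benzyl 2,4-bis(benzyloxy)-6-methylbenzoate
Conditions: BnBr (3.3 equiv), K2CO3, DMF, rt then 60 °C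
Reagents that add atoms: benzyl bromide, BrCc1ccccc1
Why: Williamson O-alkylation; the carboxylate and the free C4 phenol react at room temperature and the hydrogen-bonded C2 phenol on warming, so the free acid, which would decarboxylate, is never heated.

Step 2
Reactants: 2 benzyl 2,4-bis(benzyloxy)-6-methylbenzoate
Product: 3 2,4-bis(benzyloxy)-6-methylbenzoic acid
Conditions: KOH, DMSO/H2O (4:1), 90 °C; then 1 M HCl
Reagents that add atoms: potassium hydroxide (KOH), [K+].[OH-]
Why: Saponification by addition–elimination at the ester carbonyl; hydroxide in aqueous DMSO is reactive enough for the di-ortho-substituted benzoate, and benzyl aryl ethers are inert to base.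

Step 3
Reactants: 3 2,4-bis(benzyloxy)-6-methylbenzoic acid; 4 4-hydroxy-6-methyl-2H-pyran-2-one (triacetic acid lactone)
Product: 6 6-methyl-2-oxo-2H-pyran-4-yl 2,4-bis(benzyloxy)-6-methylbenzoate, via 2,4-bis(benzyloxy)-6-methylbenzoyl chloride 5 (not isolated)
Conditions: (COCl)2, DMF (cat.), CH2Cl2, 0 °C → rt; evaporate; 4, Et3N (1.3 equiv), CH2Cl2, 0 °C → rt
Reagents that add atoms: none
Why: Acid chloride formation, then O-acylation of the pyrone enol, a vinylogous carboxylic acid that Et3N ionises fully; without a nucleophilic catalyst the kinetically formed 4-O-acyl pyrone should not rearrange to the 3-C-acyl isomer.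

Step 4
Reactants: 7 2-chloro-1,1-dimethoxyethane (chloroacetaldehyde dimethyl acetal)
Product: 9 methoxyethyne, via sodium methoxyacetylide 8 (not isolated)
Conditions: NaNH2 (3 equiv), liq. NH3, −33 °C; evaporate NH3; cold brine, −70 °C → rt, distil into THF at −78 °C
Reagents that add atoms: none
Why: Two base-induced 1,2-eliminations (loss of methanol, then of HCl) and deprotonation give the acetylide, the classical alkoxyacetylene synthesis; protonation and distillation separate 9 from methoxide and amide, which would consume 10 and add to 12 in the next step.

Step 5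
Reactants: 9 methoxyethyne; 10 benzyl chloroformate
Product: 12 benzyl 3-methoxyprop-2-ynoate, via lithium methoxyacetylide 11 (not isolated)
Conditions: n-BuLi (1.0 equiv), THF, −78 °C; cannulate into 10 (1.5 equiv), THF, −78 °C; pH 7 buffer, 0 °C
Reagents that add atoms: none
Why: Deprotonation of the terminal alkyne and C-acylation of the lithium acetylide by the chloroformate (alkynoate synthesis); inverse addition into excess 10 keeps the acetylide away from the product, and a cold neutral work-up avoids hydration of the push-pull alkyne.

Step 6
Reactants: 13 4-methoxy-2-methylphenol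
Product: 15 2-hydroxy-5-methoxy-3-methylbenzaldehyde, via 2-(hydroxymethyl)-4-methoxy-6-methylphenol 14 (not isolated)
Conditions: MgCl2 (1.5 equiv), Et3N (3.75 equiv), (CH2O)n (6.8 equiv), MeCN, reflux; 1 M HCl
Reagents that add atoms: paraformaldehyde (reacting as formaldehyde), C=O
Why: Magnesium-mediated ortho-formylation of a phenol (Casnati–Skattebøl): the magnesium phenoxide delivers formaldehyde to the ortho carbon and a second formaldehyde oxidises the benzylic alkoxide 14 by hydride transfer; C6 is the only free ortho position of 13, so the regiochemistry is unambiguous.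

Step 7
Reactants: 15 2-hydroxy-5-methoxy-3-methylbenzaldehyde
Product: 17 5-methoxy-3-methylbenzene-1,2-diol, via 2-hydroxy-5-methoxy-3-methylphenyl formate 16 (not isolated)
Conditions: 30% H2O2, 2 M NaOH, N2, 0 °C → rt; then HCl to pH 3
Reagents that add atoms: hydrogen peroxide, OO
Why: Dakin oxidation: hydroperoxide adds to the aldehyde, the electron-rich aryl group migrates to oxygen and the formate 16 is hydrolysed in the basic medium; exclusion of air protects the electron-rich catechol.

Step 8
Reactants: 17 5-methoxy-3-methylbenzene-1,2-diol
Product: 18 1,2-bis(benzyloxy)-5-methoxy-3-methylbenzene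
Conditions: BnBr (2.3 equiv), K2CO3, DMF, 60 °C, N2
Reagents that add atoms: benzyl bromide, BrCc1ccccc1
Why: Williamson etherification of both catechol hydroxyls, which also removes the air sensitivity of 17.

Step 9
Reactants: 18 1,2-bis(benzyloxy)-5-methoxy-3-methylbenzene
Product: 20 3,4-bis(benzyloxy)-6-methoxy-2-methylbenzaldehyde, via aryl iminium chloride 19 (not isolated)
Conditions: POCl3 (1.5 equiv), DMF, 0 → 70 °C; then ice water
Reagents that add atoms: N,N-dimethylformamide, CN(C)C=O; water, O
Why: Vilsmeier–Haack formylation; 18 is an orcinol dialkyl ether with one further alkoxy group meta to both open positions, and such ethers are attacked at the position next to the methyl group, para to one oxygen and ortho to the other (C4 of 18, para to the C1 benzyloxy group), in preference to the position between two oxygens.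

Step 10
Reactants: 20 3,4-bis(benzyloxy)-6-methoxy-2-methylbenzaldehyde
Product: 21 3,4-bis(benzyloxy)-6-methoxy-2-methylbenzoic acid
Conditions: NaClO2, NaH2PO4, 2-methyl-2-butene, t-BuOH/THF/H2O, rt
Reagents that add atoms: sodium chlorite (NaClO2), [Na+].[O-]Cl=O
Why: Pinnick oxidation; chlorous acid oxidises the hindered aldehyde without touching benzyl ethers, and the alkene scavenges hypochlorous acid before it can chlorinate the electron-rich ring.

Step 11
Reactants: 6 6-methyl-2-oxo-2H-pyran-4-yl 2,4-bis(benzyloxy)-6-methylbenzoate; 12 benzyl 3-methoxyprop-2-ynoate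
Product: 23 benzyl 4-{[2,4-bis(benzyloxy)-6-methylbenzoyl]oxy}-2-methoxy-6-methylbenzoate, via bicyclic lactone adduct 22 (not isolated)
Conditions: 12 (4 equiv, added in portions), BHT (cat.), xylenes, 160 °C, sealed tube, Ar
Reagents that add atoms: none
Why: Diels–Alder reaction of the 2-pyrone diene (C3 to C6 of 6) with the alkyne of 12 gives the 2-oxabicyclo[2.2.2]octa-5,7-dien-3-one 22, which at the reaction temperature loses its lactone bridge as CO2 by retro-[4+2] and becomes the benzene ring; the closest known reaction is the benzannulation of 4-oxygenated 6-methyl-2-pyrones with alkynoates. Ring C is closed by an intermolecular [4+2] cycloaddition that forms both C2–C3 and C1–C6, the six-membered carbocycle appearing in 22 and becoming aromatic on cycloreversion. The two bridgehead stereocentres of 22 form as a racemate with their relative configuration fixed by the bicycle, and both vanish on loss of CO2, so the step leaves no stereocentre. The selectivity needed is regiochemical: pyrone C3, the β-carbon of the enol ester and the nucleophilic diene terminus, must bond to the methoxy-bearing alkyne carbon, the electrophilic β-carbon of the ynoate, while pyrone C6 bonds to the ester-bearing carbon; this matched polarisation puts the benzyl ester between methyl and methoxy and para to the acyloxy group. The methyl ynol ether has no β-hydrogen and cannot fragment to a ketene at this temperature, the hindered aroyl group resists acyl transfer, and the absence of base or nucleophile keeps the 4-O-acyl pyrone from rearranging.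

Step 12
Reactants: 23 benzyl 4-{[2,4-bis(benzyloxy)-6-methylbenzoyl]oxy}-2-methoxy-6-methylbenzoate
Product: 24 4-[(2,4-dihydroxy-6-methylbenzoyl)oxy]-2-hydroxy-6-methylbenzoic acid (lecanoric acid)
Conditions: BCl3 (8 equiv), C6HMe5 (6 equiv), CH2Cl2, −78 → 0 °C; ice water
Reagents that add atoms: none
Why: Lewis-acid dealkylation: BCl3 ionises the benzyl–oxygen bonds of both ethers and the ester and, chelated between the ring C C2 oxygen and the neighbouring carbonyl, also removes the ortho methyl group; pentamethylbenzene captures the benzyl cations so the resorcinol rings are not C-benzylated, and the aryl ester should survive at this temperature. Any material that keeps its benzyl ester is compound 25 and is carried forward directly.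

Step 13
Reactants: 24 4-[(2,4-dihydroxy-6-methylbenzoyl)oxy]-2-hydroxy-6-methylbenzoic acid
Product: 25 benzyl 4-[(2,4-dihydroxy-6-methylbenzoyl)oxy]-2-hydroxy-6-methylbenzoate
Conditions: BnBr (1.05 equiv), KHCO3 (1.2 equiv), DMF, rt
Reagents that add atoms: benzyl bromide, BrCc1ccccc1
Why: Carboxylate alkylation; KHCO3 deprotonates only the carboxylic acid, so benzyl bromide alkylates the carboxylate and leaves the three phenols free, and room temperature avoids decarboxylation and depside cleavage.

Step 14
Reactants: 21 3,4-bis(benzyloxy)-6-methoxy-2-methylbenzoic acid; 25 benzyl 4-[(2,4-dihydroxy-6-methylbenzoyl)oxy]-2-hydroxy-6-methylbenzoate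
Product: 27 benzyl 4-[(4-{[3,4-bis(benzyloxy)-6-methoxy-2-methylbenzoyl]oxy}-2-hydroxy-6-methylbenzoyl)oxy]-2-hydroxy-6-methylbenzoate, via 3,4-bis(benzyloxy)-6-methoxy-2-methylbenzoyl chloride 26 (not isolated)
Conditions: (COCl)2, DMF (cat.), CH2Cl2, 0 °C → rt; evaporate; 25 (1.0 equiv), Et3N (1.2 equiv), DMAP (0.1 equiv), CH2Cl2, −20 → 0 °C
Reagents that add atoms: none
Why: Acid chloride formation, then acylation of the most acidic and only non-hydrogen-bonded phenol (ring B C4–OH); the two C2 hydroxyls are held in six-membered hydrogen bonds to their ortho ester carbonyls and are flanked by those esters, the same discrimination on which classical depside couplings rely.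

Step 15
Reactants: 27 benzyl 4-[(4-{[3,4-bis(benzyloxy)-6-methoxy-2-methylbenzoyl]oxy}-2-hydroxy-6-methylbenzoyl)oxy]-2-hydroxy-6-methylbenzoate
Product: 28 4-({4-[(3,4-dihydroxy-6-methoxy-2-methylbenzoyl)oxy]-2-hydroxy-6-methylbenzoyl}oxy)-2-hydroxy-6-methylbenzoic acid
Conditions: H2 (1 atm), 10% Pd/C, EtOAc/THF, rt
Reagents that add atoms: none
Why: Hydrogenolysis of the two benzyl ethers and the benzyl ester under neutral conditions in a non-nucleophilic solvent; the aryl esters, the ring A methyl ether and the arenes are untouched.

## Compound list

1 | orsellinic acid (2,4-dihydroxy-6-methylbenzoic acid) | Cc1cc(O)cc(O)c1C(=O)O | starting material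
2 | benzyl 2,4-bis(benzyloxy)-6-methylbenzoate | Cc1cc(OCc2ccccc2)cc(OCc2ccccc2)c1C(=O)OCc1ccccc1 | intermediate
3 | 2,4-bis(benzyloxy)-6-methylbenzoic acid | Cc1cc(OCc2ccccc2)cc(OCc2ccccc2)c1C(=O)O | intermediate
4 | 4-hydroxy-6-methyl-2H-pyran-2-one (triacetic acid lactone) | Cc1cc(O)cc(=O)o1 | starting material
5 | 2,4-bis(benzyloxy)-6-methylbenzoyl chloride | Cc1cc(OCc2ccccc2)cc(OCc2ccccc2)c1C(=O)Cl | intermediate (not isolated)
6 | 6-methyl-2-oxo-2H-pyran-4-yl 2,4-bis(benzyloxy)-6-methylbenzoate | Cc1cc(OC(=O)c2c(C)cc(OCc3ccccc3)cc2OCc2ccccc2)cc(=O)o1 | intermediate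
7 | 2-chloro-1,1-dimethoxyethane (chloroacetaldehyde dimethyl acetal) | COC(CCl)OC | starting material
8 | sodium methoxyacetylide | [Na]C#COC | intermediate (not isolated)
9 | methoxyethyne | C#COC | intermediate
10 | benzyl chloroformate | O=C(Cl)OCc1ccccc1 | starting material
11 | lithium methoxyacetylide | [Li]C#COC | intermediate (not isolated)
12 | benzyl 3-methoxyprop-2-ynoate | COC#CC(=O)OCc1ccccc1 | intermediate
13 | 4-methoxy-2-methylphenol | COc1ccc(O)c(C)c1 | starting material
14 | 2-(hydroxymethyl)-4-methoxy-6-methylphenol (present as its magnesium phenoxide) | COc1cc(C)c(O)c(CO)c1 | intermediate (not isolated)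
15 | 2-hydroxy-5-methoxy-3-methylbenzaldehyde | COc1cc(C)c(O)c(C=O)c1 | intermediate
16 | 2-hydroxy-5-methoxy-3-methylphenyl formate | COc1cc(C)c(O)c(OC=O)c1 | intermediate (not isolated)
17 | 5-methoxy-3-methylbenzene-1,2-diol | COc1cc(C)c(O)c(O)c1 | intermediate
18 | 1,2-bis(benzyloxy)-5-methoxy-3-methylbenzene | COc1cc(C)c(OCc2ccccc2)c(OCc2ccccc2)c1 | intermediate
19 | N-{[3,4-bis(benzyloxy)-6-methoxy-2-methylphenyl]methylidene}-N-methylmethanaminium chloride | COc1cc(OCc2ccccc2)c(OCc2ccccc2)c(C)c1C=[N+](C)C.[Cl-] | intermediate (not isolated)
20 | 3,4-bis(benzyloxy)-6-methoxy-2-methylbenzaldehyde | COc1cc(OCc2ccccc2)c(OCc2ccccc2)c(C)c1C=O | intermediate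
21 | 3,4-bis(benzyloxy)-6-methoxy-2-methylbenzoic acid | COc1cc(OCc2ccccc2)c(OCc2ccccc2)c(C)c1C(=O)O | intermediate
22 | benzyl 8-{[2,4-bis(benzyloxy)-6-methylbenzoyl]oxy}-5-methoxy-1-methyl-3-oxo-2-oxabicyclo[2.2.2]octa-5,7-diene-6-carboxylate (racemic; bridgehead configurations fixed by the bicycle) | CC12OC(=O)C(C(OC)=C1C(=O)OCc1ccccc1)C(OC(=O)c1c(C)cc(OCc3ccccc3)cc1OCc1ccccc1)=C2 | intermediate (not isolated)
23 | benzyl 4-{[2,4-bis(benzyloxy)-6-methylbenzoyl]oxy}-2-methoxy-6-methylbenzoate | COc1cc(OC(=O)c2c(C)cc(OCc3ccccc3)cc2OCc2ccccc2)cc(C)c1C(=O)OCc1ccccc1 | intermediate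
24 | 4-[(2,4-dihydroxy-6-methylbenzoyl)oxy]-2-hydroxy-6-methylbenzoic acid (lecanoric acid) | Cc1cc(O)cc(O)c1C(=O)Oc1cc(C)c(C(=O)O)c(O)c1 | intermediate
25 | benzyl 4-[(2,4-dihydroxy-6-methylbenzoyl)oxy]-2-hydroxy-6-methylbenzoate | Cc1cc(O)cc(O)c1C(=O)Oc1cc(C)c(C(=O)OCc2ccccc2)c(O)c1 | intermediate
26 | 3,4-bis(benzyloxy)-6-methoxy-2-methylbenzoyl chloride | COc1cc(OCc2ccccc2)c(OCc2ccccc2)c(C)c1C(=O)Cl | intermediate (not isolated)
27 | benzyl 4-[(4-{[3,4-bis(benzyloxy)-6-methoxy-2-methylbenzoyl]oxy}-2-hydroxy-6-methylbenzoyl)oxy]-2-hydroxy-6-methylbenzoate | COc1cc(OCc2ccccc2)c(OCc2ccccc2)c(C)c1C(=O)Oc1cc(C)c(C(=O)Oc2cc(C)c(C(=O)OCc3ccccc3)c(O)c2)c(O)c1 | intermediate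
28 | 4-({4-[(3,4-dihydroxy-6-methoxy-2-methylbenzoyl)oxy]-2-hydroxy-6-methylbenzoyl}oxy)-2-hydroxy-6-methylbenzoic acid | COc1cc(O)c(O)c(C)c1C(=O)Oc1cc(C)c(C(=O)Oc2cc(C)c(C(=O)O)c(O)c2)c(O)c1 | target

## Step count and least certain steps

Total step count: 15. Longest linear sequence: 8 steps (steps 1, 2, 3, 11, 12, 13, 14 and 15, from 1 to 28). The dienophile branch (steps 4 and 5) and the ring A branch (steps 6 to 10) are convergent.

**Step 11 (key step).**
- Risk: thermal oligomerisation of the polarised ynoate may outrun the cycloaddition. The methoxy donor raises the alkyne LUMO and the acyloxy pyrone is only a moderately activated diene, so the temperature window between no reaction and decomposition of 12 may be narrow. A second possibility is cycloaddition in the reversed orientation if the polarisation of the two partners is weaker than assumed.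
- Fallback: the classical depside assembly, which sets out from 1 and 3 and comes back at 24. Acid 1 is alkylated at the carboxylate only (BnBr, KHCO3, DMF) to benzyl 2,4-dihydroxy-6-methylbenzoate F1. Its C4 hydroxyl is acylated with acid chloride 5, prepared from 3 as in step 3 (Et3N, DMAP cat., CH2Cl2), to give benzyl 4-{[2,4-bis(benzyloxy)-6-methylbenzoyl]oxy}-2-hydroxy-6-methylbenzoate F2. Hydrogenolysis (H2, Pd/C, EtOAc) then gives 24, and the route continues with step 13.

**Step 5.**
- Risk: addition of the acetylide to the carbonyl or to the electrophilic alkyne carbon of the product as it forms, and hydration or oligomerisation of the push-pull alkyne during isolation.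
- Fallback: carboxylation instead of acylation, setting out from 9 and coming back at 12. The lithium acetylide from 9 and n-BuLi is quenched with CO2 to give lithium 3-methoxyprop-2-ynoate F3, a salt that cannot be attacked by further acetylide. F3 is alkylated at oxygen with benzyl bromide in DMF to give 12.

**Step 12.**
- Risk: incomplete removal of the chelated methyl group at temperatures low enough to spare the aryl ester, ring C-benzylation by benzyl cations that escape the scavenger, and decarboxylation of the liberated salicylic acid if the work-up warms.
- Fallback: the two dealkylations are separated, setting out from 23 and coming back at 24. Hydrogenolysis of 23 (H2, Pd/C, EtOAc) removes the three benzyl groups under neutral conditions and gives 4-[(2,4-dihydroxy-6-methylbenzoyl)oxy]-2-methoxy-6-methylbenzoic acid F4. A small excess of BCl3 at −20 to 0 °C then has to remove only the one methyl group chelated to the free carboxyl, with no benzyl cation present, and gives 24.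

**Step 14.**
- Risk: loss of site selectivity (acylation of a hydrogen-bonded C2 hydroxyl or double acylation) and base-induced acyl transfer between phenols. The di-ortho-substituted acid chloride needs nucleophilic catalysis to react at a useful rate, and such conditions narrow the difference between the hydroxyls.
- Fallback: the free hydroxyls are reduced to one before acylation, setting out from 25 and coming back at 28.
  - Silylation with TIPSCl and imidazole in DMF, a reagent that does not touch chelated phenols, gives benzyl 2-hydroxy-4-[(2-hydroxy-6-methyl-4-{[tri(propan-2-yl)silyl]oxy}benzoyl)oxy]-6-methylbenzoate F5.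
  - Benzylation of both C2 hydroxyls (BnBr, K2CO3, acetone, reflux) gives benzyl 2-(benzyloxy)-4-[(2-(benzyloxy)-6-methyl-4-{[tri(propan-2-yl)silyl]oxy}benzoyl)oxy]-6-methylbenzoate F6.
  - Desilylation with Bu4NF buffered with AcOH gives benzyl 2-(benzyloxy)-4-{[2-(benzyloxy)-4-hydroxy-6-methylbenzoyl]oxy}-6-methylbenzoate F7.
  - Acylation of the single free hydroxyl with excess 26 (Et3N, DMAP) gives benzyl 2-(benzyloxy)-4-({2-(benzyloxy)-4-[(3,4-bis(benzyloxy)-6-methoxy-2-methylbenzoyl)oxy]-6-methylbenzoyl}oxy)-6-methylbenzoate F8.
  - Hydrogenolysis (H2, Pd/C, EtOAc/THF) removes all five benzyl groups and gives 28.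

## Further compounds

F1 | step 11 | benzyl 2,4-dihydroxy-6-methylbenzoate | Cc1cc(O)cc(O)c1C(=O)OCc1ccccc1
F2 | step 11 | benzyl 4-{[2,4-bis(benzyloxy)-6-methylbenzoyl]oxy}-2-hydroxy-6-methylbenzoate | Cc1cc(OCc2ccccc2)cc(OCc2ccccc2)c1C(=O)Oc1cc(C)c(C(=O)OCc2ccccc2)c(O)c1
F3 | step 5 | lithium 3-methoxyprop-2-ynoate | [Li+].COC#CC(=O)[O-]
F4 | step 12 | 4-[(2,4-dihydroxy-6-methylbenzoyl)oxy]-2-methoxy-6-methylbenzoic acid | COc1cc(OC(=O)c2c(C)cc(O)cc2O)cc(C)c1C(=O)O
F5 | step 14 | benzyl 2-hydroxy-4-[(2-hydroxy-6-methyl-4-{[tri(propan-2-yl)silyl]oxy}benzoyl)oxy]-6-methylbenzoate | Cc1cc(O[Si](C(C)C)(C(C)C)C(C)C)cc(O)c1C(=O)Oc1cc(C)c(C(=O)OCc2ccccc2)c(O)c1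
F6 | step 14 | benzyl 2-(benzyloxy)-4-[(2-(benzyloxy)-6-methyl-4-{[tri(propan-2-yl)silyl]oxy}benzoyl)oxy]-6-methylbenzoate | Cc1cc(O[Si](C(C)C)(C(C)C)C(C)C)cc(OCc2ccccc2)c1C(=O)Oc1cc(C)c(C(=O)OCc2ccccc2)c(OCc2ccccc2)c1
F7 | step 14 | benzyl 2-(benzyloxy)-4-{[2-(benzyloxy)-4-hydroxy-6-methylbenzoyl]oxy}-6-methylbenzoate | Cc1cc(O)cc(OCc2ccccc2)c1C(=O)Oc1cc(C)c(C(=O)OCc2ccccc2)c(OCc2ccccc2)c1
F8 | step 14 | benzyl 2-(benzyloxy)-4-({2-(benzyloxy)-4-[(3,4-bis(benzyloxy)-6-methoxy-2-methylbenzoyl)oxy]-6-methylbenzoyl}oxy)-6-methylbenzoate | COc1cc(OCc2ccccc2)c(OCc2ccccc2)c(C)c1C(=O)Oc1cc(C)c(C(=O)Oc2cc(C)c(C(=O)OCc3ccccc3)c(OCc3ccccc3)c2)c(OCc2ccccc2)c1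
A1 | alternative 1 | tert-butyl 3-(benzyloxy)-4,6-dihydroxy-2-methylbenzoate | Cc1c(OCc2ccccc2)c(O)cc(O)c1C(=O)OC(C)(C)C
A2 | alternative 1 | tert-butyl 6-(benzyloxy)-7,7-dimethoxy-3,5-dioxooctanoate (racemic) | CC(OC)(OC)C(OCc1ccccc1)C(=O)CC(=O)CC(=O)OC(C)(C)C
A3 | alternative 2 | benzyl 2-(benzyloxy)-4-({2-hydroxy-4-[(4-methoxybenzyl)oxy]-6-methylbenzoyl}oxy)-6-methylbenzoate | Cc1cc(OCc2ccc(OC)cc2)cc(O)c1C(=O)Oc1cc(C)c(C(=O)OCc2ccccc2)c(OCc2ccccc2)c1
A4 | alternative 2 | benzyl 2-(benzyloxy)-4-{[(2E)-5-diazo-3-methyl-4-oxopent-2-enoyl]oxy}-6-methylbenzoate | [N-]=[N+]=CC(=O)/C(C)=C/C(=O)Oc1cc(C)c(C(=O)OCc2ccccc2)c(OCc2ccccc2)c1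
A5 | alternative 2 | 1-[(ethynyloxy)methyl]-4-methoxybenzene | C#COCc1ccc(OC)cc1
A6 | alternative 3 | benzyl 4-[(2,4-dihydroxy-6-methylbenzoyl)oxy]-2-hydroxy-6-methylbenzoate | Cc1cc(O)cc(O)c1C(=O)Oc1cc(C)c(C(=O)OCc2ccccc2)c(O)c1
A7 | alternative 3 | 6-(2,4-dioxopentyl)-2,2-dimethyl-4H-1,3-dioxin-4-one | CC(=O)CC(=O)CC1=CC(=O)OC(C)(C)O1
A8 | alternative 3 | benzyl 2,4-dihydroxy-6-methylbenzoate | Cc1cc(O)cc(O)c1C(=O)OCc1ccccc1
A9 | alternative 3 | benzyl 2-hydroxy-6-methyl-4-[(3,5,7-trioxooctanoyl)oxy]benzoate | CC(=O)CC(=O)CC(=O)CC(=O)Oc1cc(C)c(C(=O)OCc2ccccc2)c(O)c1
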